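**Strategy.** The route rests on one disconnection: the C3–C4 bond of the heptadecan-2-one chain, between the ketone's outer α-carbon and the tetradecyl residue. The key step exploits the position of the C2 carbonyl between benzylic C1, acidified by both the resorcinol ring and the carbonyl, and C3. Double deprotonation of commercial 1-(3,5-dimethoxyphenyl)propan-2-one gives an α,α′-dianion in which C1 is locked in the delocalised enolate, while the later-formed, more basic C3 carbanion alone attacks 1-bromotetradecane. The whole carbon skeleton is thus assembled in one operation without any activating group. Cleavage of the two methyl ethers then gives the target.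

Key step: step 1

Remark: the target has no stereocentre and no double-bond geometry, so no stereocontrol is needed; the phenols are carried as methyl ethers because ketone 1 and bromide 2 are both taken as purchasable.

**Step 1**
Reactants: 1 1-(3,5-dimethoxyphenyl)propan-2-one; 2 1-bromotetradecane
Product: 5 1-(3,5-dimethoxyphenyl)heptadecan-2-one, via dipotassium ketone dianion 3 (not isolated), via potassium enolate 4 (not isolated)
Conditions: KNH2 (2.05 equiv, from K, cat. Fe(NO3)3), liq. NH3/THF, –33 °C; then 2 (1.0 equiv) in THF, –33 °C; solid NH4Cl
Reagents that add atoms: none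
Why: The first equivalent of amide removes the doubly activated benzylic C1–H to give the ring-conjugated enolate, and the second removes a C3–H to give the 1,3-dianion 3. The C3 carbanion is the later-formed, less delocalised and therefore more nucleophilic site, so SN2 displacement of bromide from the primary halide 2 should take place there and form the C3–C4 bond, leaving the benzylic enolate 4, which is protonated by NH4Cl. The closest known reaction type is the alkylation of ketone α,α′-dianions generated from benzyl methyl ketones with potassium amide in liquid ammonia, which follows the same logic as β-keto ester dianion alkylation. No ring is closed and no stereocentre is formed. The step needs C3- over C1- and O-alkylation and mono- over dialkylation: the first is secured by the charge distribution of the dianion, the second because the product 4 is a monoanion whose C3–H is not removed once the amide is consumed. The methyl ethers are inert to amide, which does not metalate the ring.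

**Step 2**
Reactants: 5 1-(3,5-dimethoxyphenyl)heptadecan-2-one
Product: 7 1-(3,5-dihydroxyphenyl)heptadecan-2-one, via bis(dibromoboryl) ether 6 (not isolated)
Conditions: BBr3 (3 equiv), CH2Cl2, –78 °C to rt; then H2O, 0 °C
Reagents that add atoms: none
Why: Lewis acid-mediated cleavage of aryl methyl ethers: BBr3 coordinates each ether oxygen and bromide attacks the methyl group, and the aryloxyboranes 6 hydrolyse on quench, while the ketone, the benzylic CH2 and the alkyl chain should be inert and the meta-phenols cannot close a ring onto C2.

**Compound list**
1 | 1-(3,5-dimethoxyphenyl)propan-2-one | COc1cc(CC(C)=O)cc(OC)c1 | starting material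
2 | 1-bromotetradecane | CCCCCCCCCCCCCCBr | starting material
3 | dipotassium α,α′-dianion of 1 (C1=C2 enolate with C3 carbanion) | [K+].[K+].[CH2-]C([O-])=Cc1cc(OC)cc(OC)c1 | intermediate
4 | potassium C1=C2 enolate of 1-(3,5-dimethoxyphenyl)heptadecan-2-one | [K+].CCCCCCCCCCCCCCCC([O-])=Cc1cc(OC)cc(OC)c1 | intermediate
5 | 1-(3,5-dimethoxyphenyl)heptadecan-2-one | CCCCCCCCCCCCCCCC(=O)Cc1cc(OC)cc(OC)c1 | intermediate
6 | 1-[3,5-bis(dibromoboryloxy)phenyl]heptadecan-2-one | CCCCCCCCCCCCCCCC(=O)Cc1cc(OB(Br)Br)cc(OB(Br)Br)c1 | intermediate
7 | 1-(3,5-dihydroxyphenyl)heptadecan-2-one | CCCCCCCCCCCCCCCC(=O)Cc1cc(O)cc(O)c1 | target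

**Total step count:** 2
**Longest linear sequence:** 2

**Steps most likely to fail** (the route has only two steps, so both are ranked and there is no third)

1. Step 1. The second deprotonation may be incomplete. Free amide would then consume the bromide by substitution or elimination, and the remaining mono-enolate would alkylate at benzylic C1 or on oxygen. Proton transfer between dianion and product enolate could also lead to a second alkylation at C3. Fallback: the same C3–C4 bond would be made by a β-keto ester alkylation, in which C3 is the most acidic carbon by design. The fallback sets out from compound 2 and comes back to the route at compound 5. Purchased 3,5-dimethoxyphenylacetic acid F1 would be condensed with Meldrum's acid (DCC, DMAP, CH2Cl2, 0 °C to rt) to the acyl Meldrum's acid F2. Reflux of F2 in methanol should give methyl 4-(3,5-dimethoxyphenyl)-3-oxobutanoate F3. Its C2 methylene would be alkylated with 2 (K2CO3, cat. n-Bu4NI, DMF, 60 °C) to racemic methyl 2-[(3,5-dimethoxyphenyl)acetyl]hexadecanoate F4. Krapcho dealkoxycarbonylation (LiCl, wet DMSO, 150 °C) should then deliver 5.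

2. Step 2. Cleavage of the second methyl ether may stall. Alternatively, the Lewis and Brønsted acid present during cleavage and quench may promote condensation of the enolisable ketone with the electron-rich ring. Fallback: the phenols would be carried as benzyl ethers, so that the end-game is a neutral hydrogenolysis. The fallback sets out from compound 2 and comes back at compound 7. Purchased 1,3-bis(benzyloxy)-5-bromobenzene F5 would be converted by Pd-catalysed mono-α-arylation of acetone ([Pd(cinnamyl)Cl]2, Mor-DalPhos, Cs2CO3, acetone, 90 °C) into 1-[3,5-bis(benzyloxy)phenyl]propan-2-one F6. Dianion alkylation with 2 under the conditions of step 1 would pass through the dipotassium dianion F7 and the potassium enolate F8 (neither isolated) to 1-[3,5-bis(benzyloxy)phenyl]heptadecan-2-one F9. Hydrogenolysis (H2, Pd/C, EtOAc/EtOH, rt) should then release 7.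

**Further compounds**
F1 | step 1 | 3,5-dimethoxyphenylacetic acid (purchased) | COc1cc(CC(O)=O)cc(OC)c1
F2 | step 1 | 5-[2-(3,5-dimethoxyphenyl)-1-hydroxyethylidene]-2,2-dimethyl-1,3-dioxane-4,6-dione | COc1cc(CC(O)=C2C(=O)OC(C)(C)OC2=O)cc(OC)c1
F3 | step 1 | methyl 4-(3,5-dimethoxyphenyl)-3-oxobutanoate | COC(=O)CC(=O)Cc1cc(OC)cc(OC)c1
F4 | step 1 | methyl 2-[(3,5-dimethoxyphenyl)acetyl]hexadecanoate (racemic) | CCCCCCCCCCCCCCC(C(=O)OC)C(=O)Cc1cc(OC)cc(OC)c1
F5 | step 2 | 1,3-bis(benzyloxy)-5-bromobenzene (purchased) | Brc1cc(OCc2ccccc2)cc(OCc2ccccc2)c1
F6 | step 2 | 1-[3,5-bis(benzyloxy)phenyl]propan-2-one | CC(=O)Cc1cc(OCc2ccccc2)cc(OCc2ccccc2)c1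
F7 | step 2 | dipotassium α,α′-dianion of F6 | [K+].[K+].[CH2-]C([O-])=Cc1cc(OCc2ccccc2)cc(OCc2ccccc2)c1
F8 | step 2 | potassium C1=C2 enolate of F9 | [K+].CCCCCCCCCCCCCCCC([O-])=Cc1cc(OCc2ccccc2)cc(OCc2ccccc2)c1
F9 | step 2 | 1-[3,5-bis(benzyloxy)phenyl]heptadecan-2-one | CCCCCCCCCCCCCCCC(=O)Cc1cc(OCc2ccccc2)cc(OCc2ccccc2)c1
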